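**Retrosynthetic overview**

- Target 14 is the primary palmitate of keto diol 12. The ester C–O bond is cut last (palmitoyl chloride 13), and a benzyl ether carries the primary oxygen through the route.
- The strategy rests on the one ring, a cyclohexanone (C1 = carbinol carbon, C4 = ketone carbon): C3 and C5 are both enolisable α-carbons of C4, and C2 and C6 are both CH2 groups on the oxygen-bearing C1.
- Cutting C2–C3 and C5–C6 therefore gives an acetone 1,3-dianion (as N,N-dimethylhydrazone 5) and the 2-substituted epichlorohydrin 4, whose epoxide oxygen becomes the C1 hydroxyl. The ring is formed once, in step 3.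
- Epoxide 4 comes from allylsilane 1 and benzyl chloromethyl ether 2 by Hosomi–Sakurai allylation, then epoxidation.

Key step: step 3

Remark on the chemistry: the target has no stereocentre (C1 lies on the mirror plane of the ring), so chiral intermediates 4 and 7 are used as racemates.

**Step 1**
Reactants: 1 [2-(chloromethyl)allyl]trimethylsilane; 2 benzyl chloromethyl ether
Product: 3 ({[3-(chloromethyl)but-3-en-1-yl]oxy}methyl)benzene
Conditions: 1 (1.2 equiv), freshly distilled 2, SnCl4 (20 mol %), CH2Cl2, −78 → −40 °C
Reagents that add atoms: none
Why: Hosomi–Sakurai allylation, in which SnCl4 ionises the α-chloro ether to a benzyloxymethyl oxocarbenium ion that is attacked by the γ-carbon of the allylsilane with loss of Me3SiCl, so the transposed 1,1-disubstituted alkene should form with the oxygen already benzylated and no free chloro alcohol that could close to a tetrahydrofuran.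

**Step 2**
Reactants: 3 ({[3-(chloromethyl)but-3-en-1-yl]oxy}methyl)benzene
Product: 4 2-[2-(benzyloxy)ethyl]-2-(chloromethyl)oxirane (racemic)
Conditions: mCPBA (1.5 equiv), NaHCO3, CH2Cl2, 0 °C → rt
Reagents that add atoms: mCPBA, OOC(=O)c1cccc(Cl)c1
Why: Prilezhaev epoxidation of the only alkene, buffered so that 3-chlorobenzoic acid does not open the epoxide; the quaternary stereocentre forms as a racemate, which is immaterial because it ceases to be a stereocentre in step 3.

**Step 3**
Reactants: 5 acetone N,N-dimethylhydrazone; 4 2-[2-(benzyloxy)ethyl]-2-(chloromethyl)oxirane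
Product: 10 4-[2-(benzyloxy)ethyl]-4-hydroxycyclohexan-1-one N,N-dimethylhydrazone, via lithium azaenolate of acetone dimethylhydrazone 6 (not isolated), via epoxy hydrazone 7 (not isolated), via lithium azaenolate of the epoxy hydrazone 8 (not isolated), via lithium alkoxide of the ring-closed hydrazone 9 (not isolated)
Conditions: LiN(iPr)2 (1.05 equiv), THF, 0 °C; then 4, −78 → 0 °C; then LiN(iPr)2 (1.2 equiv), −78 °C → rt; H2O quench
Reagents that add atoms: none
Why: Proposed new method: LiN(iPr)2 turns 5 into azaenolate 6, whose carbon attacks 4 at either primary terminus (direct displacement of chloride, or opening at the epoxide CH2 followed by closure of the chlorohydrin alkoxide onto CH2Cl), and both paths converge on epoxy hydrazone 7 with C2–C3 formed. A second equivalent of base removes a proton from the remaining methyl group of 7, the less substituted α-carbon as is usual for dimethylhydrazones, to give 8, which opens the epoxide by intramolecular SN2 attack at its CH2 terminus, forming C5–C6 and the cyclohexane ring in a 6-endo epoxide opening and releasing the C1 alkoxide 9, protonated on quench. The closest known reaction types are the sequential α,α′-dialkylation of ketone N,N-dimethylhydrazone azaenolates, the use of epichlorohydrin as a 1,3-dielectrophile and carbanion epoxide-opening ring closures of the Stork epoxynitrile kind; their combination in one flask with this electrophile has not been shown. No stereocentre is created, because C1 lies on the mirror plane of the new ring and the stereocentre of racemic 4 and 7 disappears on closure. The step needs attack at CH2 (six-membered ring) and not at C1 (five-membered ring), which the full substitution of C1 secures by blocking backside attack there, and it needs C- and not N-alkylation, which is the normal course for lithium azaenolates; if some chlorohydrin alkoxide survives the first stage, displacement of its chloride by the second azaenolate gives the same ring.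

**Step 4**
Reactants: 10 4-[2-(benzyloxy)ethyl]-4-hydroxycyclohexan-1-one N,N-dimethylhydrazone
Product: 11 4-[2-(benzyloxy)ethyl]-4-hydroxycyclohexan-1-one
Conditions: saturated aqueous oxalic acid, Et2O, rt
Reagents that add atoms: water, O
Why: Acid-catalysed two-phase hydrolysis of the N,N-dimethylhydrazone, in which the hydrazine is drawn into the aqueous layer as its oxalate while the tertiary alcohol and the benzyl ether should be untouched at this mild acidity.

**Step 5**
Reactants: 11 4-[2-(benzyloxy)ethyl]-4-hydroxycyclohexan-1-one
Product: 12 4-hydroxy-4-(2-hydroxyethyl)cyclohexan-1-one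
Conditions: H2 (1 atm), 10 % Pd/C, EtOAc, rt
Reagents that add atoms: none
Why: Catalytic hydrogenolysis of the benzyl ether; the saturated ketone and the tertiary alcohol should not be reduced at one atmosphere of hydrogen in a non-alcoholic solvent.

**Step 6**
Reactants: 12 4-hydroxy-4-(2-hydroxyethyl)cyclohexan-1-one; 13 palmitoyl chloride
Product: 14 2-(1-hydroxy-4-oxocyclohexyl)ethyl hexadecanoate
Conditions: 13 (1.05 equiv), pyridine, CH2Cl2, 0 °C
Reagents that add atoms: none
Why: Chemoselective O-acylation (nucleophilic acyl substitution) of the unhindered primary hydroxyl; the tertiary hydroxyl on C1 should not react with an acid chloride and pyridine at 0 °C without an acyl-transfer catalyst.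

**Compound list**

1 | [2-(chloromethyl)allyl]trimethylsilane | C[Si](C)(C)CC(=C)CCl | starting material
2 | benzyl chloromethyl ether | ClCOCc1ccccc1 | starting material
3 | ({[3-(chloromethyl)but-3-en-1-yl]oxy}methyl)benzene | ClCC(=C)CCOCc1ccccc1 | intermediate
4 | 2-[2-(benzyloxy)ethyl]-2-(chloromethyl)oxirane (racemic) | ClCC1(CCOCc2ccccc2)CO1 | intermediate
5 | acetone N,N-dimethylhydrazone | CC(C)=NN(C)C | starting material
6 | lithium azaenolate of acetone N,N-dimethylhydrazone | [Li]CC(C)=NN(C)C | intermediate (not isolated)
7 | 4-{2-[2-(benzyloxy)ethyl]oxiran-2-yl}butan-2-one N,N-dimethylhydrazone (racemic) | CC(=NN(C)C)CCC1(CCOCc2ccccc2)CO1 | intermediate (not isolated)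
8 | lithium azaenolate of 7, lithiated at the methyl group | [Li]CC(=NN(C)C)CCC1(CCOCc2ccccc2)CO1 | intermediate (not isolated)
9 | lithium 1-[2-(benzyloxy)ethyl]-4-(dimethylhydrazinylidene)cyclohexan-1-olate | [Li]OC1(CCOCc2ccccc2)CCC(=NN(C)C)CC1 | intermediate (not isolated)
10 | 4-[2-(benzyloxy)ethyl]-4-hydroxycyclohexan-1-one N,N-dimethylhydrazone | CN(C)N=C1CCC(O)(CCOCc2ccccc2)CC1 | intermediate
11 | 4-[2-(benzyloxy)ethyl]-4-hydroxycyclohexan-1-one | O=C1CCC(O)(CCOCc2ccccc2)CC1 | intermediate
12 | 4-hydroxy-4-(2-hydroxyethyl)cyclohexan-1-one | O=C1CCC(O)(CCO)CC1 | intermediate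
13 | palmitoyl chloride (hexadecanoyl chloride) | CCCCCCCCCCCCCCCC(=O)Cl | starting material
14 | 2-(1-hydroxy-4-oxocyclohexyl)ethyl hexadecanoate | CCCCCCCCCCCCCCCC(=O)OCCC1(O)CCC(=O)CC1 | target

**Totals**

Total step count: 6. Longest linear sequence: 6 steps (1 and 2 → 3 → 4 → 10 → 11 → 12 → 14).

**Steps most likely to fail**

Step 3 (Proposed new method). The one-flask annulation may fail in several ways: base-induced isomerisation of the epoxide to an allylic alkoxide before the second azaenolate forms, intermolecular reaction of azaenolate 8 with unreacted 4 or with 7 leading to oligomers, or a ring closure too slow to compete with proton transfer. The fallback buys the ring instead of making it; it sets out from 2 and comes back to the route at 11. Compound 2 is stannylated with Bu3SnLi (from Bu3SnH and LiN(iPr)2, THF, −78 °C) to give tributyl[(benzyloxy)methyl]stannane F1. Commercial 1,4-dioxaspiro[4.5]decan-8-one is converted by Corey–Chaykovsky methylenation (trimethylsulfoxonium iodide, NaH, DMSO) into the spiro-epoxide 1,7,10-trioxadispiro[2.2.4.2]dodecane F2. Tin–lithium exchange of F1 (n-BuLi, THF, −78 °C) gives (benzyloxymethyl)lithium F3, which should open F2 at its CH2 terminus in the presence of BF3·OEt2 to give 8-[2-(benzyloxy)ethyl]-1,4-dioxaspiro[4.5]decan-8-ol F4. Mild acid hydrolysis of the dioxolane (pyridinium 4-toluenesulfonate, acetone/H2O) then gives 11.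

Step 1. The chloromethyl group lowers the nucleophilicity of the allylsilane, so protodesilylation by adventitious HCl or a further Prins-type reaction of the product alkene with the oxocarbenium ion may erode the allylation. The fallback sets out from 2 and comes back at 3. SN2 coupling of 2 with commercial 2-methylallylmagnesium chloride (THF, 0 °C) gives {[(3-methylbut-3-en-1-yl)oxy]methyl}benzene F5. Ene-type allylic chlorination with HOCl generated from Ca(OCl)2 and CO2 (CH2Cl2/H2O, 0 °C) should then deliver 3; any isomeric trisubstituted allylic chloride is removed by chromatography.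

Step 6. Over-acylation at the tertiary hydroxyl may occur, or acylation may be sluggish if the keto diol rests partly as a bicyclic hemiketal. The fallback sets out from 12 and comes back at 14. It is a Mitsunobu esterification with palmitic acid (PPh3, diisopropyl azodicarboxylate, THF, 0 °C → rt): the primary alcohol is activated as an alkoxyphosphonium ion and displaced by palmitate, a mode in which the tertiary alcohol cannot take part. No new compound is made on the way.

**Further compounds**

F1 | step 3 | tributyl[(benzyloxy)methyl]stannane | CCCC[Sn](CCCC)(CCCC)COCc1ccccc1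
F2 | step 3 | 1,7,10-trioxadispiro[2.2.4.2]dodecane | C1OC12CCC3(CC2)OCCO3
F3 | step 3 | (benzyloxymethyl)lithium | [Li]COCc1ccccc1
F4 | step 3 | 8-[2-(benzyloxy)ethyl]-1,4-dioxaspiro[4.5]decan-8-ol | OC1(CCOCc2ccccc2)CCC2(CC1)OCCO2
F5 | step 1 | {[(3-methylbut-3-en-1-yl)oxy]methyl}benzene | CC(=C)CCOCc1ccccc1
F0 | step 6 | none | none
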